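- At early times in the north run, side product A took 0.169 of the substrate lost up to 25.0 s. Between 50.0 s and 90.0 s, this selectivity fell to 0.0603.

| flask | substrate | coupling partner | protic impurity | remark | time |
|---|---|---|---|---|---|
| north | 20 mM | 26 mM | 6 mM | the very flask that is asked about, followed so far |  |
| south-west | 20 mM | 26 mM | 12 mM | run made earlier |  |
| flask | 20 mM | 26.0 mM | 6.00 mM |  | 3.0 min |

| run | time / s | intermediate A / % | intermediate C / % | target / % | side product B / % | substrate / % | side product A / % | intermediate B / % |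
|---|---|---|---|---|---|---|---|---|
| north | 10.0 | 9.9 | 0 | 1.7 | 0 | 83.3 | 2.6 | 2.8 |
| north | 15.0 | 13.0 | 0.4 | 1.7 | 0 | 75.0 | 3.7 | 4.7 |
| north | 25.0 | 17.2 | 2.4 | 3.6 | 0 | 62.7 | 6.3 | 9.1 |
| north | 40.0 | 20.1 | 4.4 | 4.9 | 0 | 48.5 | 6.7 | 15.0 |
| north | 50.0 | 20.3 | 6.0 | 6.0 | 0.7 | 40.4 | 8.0 | 18.4 |
| north | 80.0 | 21.4 | 10.2 | 7.2 | 1.5 | 24.3 | 8.9 | 26.3 |
| north | 90.0 | 20.8 | 11.2 | 7.6 | 1.7 | 20.5 | 9.2 | 27.7 |
| south-west | 10.0 | 10.5 | 0.7 | 1.5 | 0.2 | 82.8 | 2.8 | 2.4 |
| south-west | 12.0 | 11.5 | 1.5 | 2.0 | 0.1 | 79.7 | 2.9 | 2.6 |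
| south-west | 20.0 | 15.6 | 1.4 | 2.8 | 0 | 69.3 | 5.4 | 6.5 |
| south-west | 30.0 | 18.3 | 3.2 | 4.3 | 0.5 | 57.7 | 6.0 | 10.7 |
| south-west | 50.0 | 22.0 | 5.7 | 6.1 | 0.4 | 40.8 | 6.9 | 17.6 |
| south-west | 80.0 | 23.1 | 10.4 | 8.0 | 1.6 | 24.6 | 9.0 | 25.0 |

(scatter of a reading: 0.3 percentage points)

- the largest share of what was charged as substrate, at 3.0 min belongs to (side product B / side product A / intermediate C / intermediate A / intermediate B / target)
- the largest share itself, whichever of these holds it, in percent of the substrate charged

- The two numbers that clash: I took side product A to need coupling partner, so this fall put c(coupling partner) in the north run at 0.357 of its early level, yet intermediate B and side product A together held 7.04 mM of the 26.0 mM charged at 80.0 s.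
- I cleared this up with the hidden draw, the coupling partner gone minus the coupling partner found in those two species: 9.68 mM, a reading with wide scatter.
- So I expected intermediate B to keep its lead in this flask while its rise faded, from 3.4 percentage points to 1.4 points per 10.0 s.
- The forecast named intermediate B at 28%: “Intermediate B should still lead, near its plateau”.
- The flask gives intermediate B at 31.9%, ahead of intermediate C at 19.7%.

    substrate + coupling partner → side product A (k = 0.130 M⁻¹ s⁻¹)
    substrate → intermediate A (k = 0.0140 s⁻¹)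
    substrate → target (k = 0.00180 s⁻¹)
    coupling partner + intermediate A ⇌ intermediate B (K = 390 M⁻¹, k = 1.70 M⁻¹ s⁻¹)
    intermediate A → intermediate C (k = 0.00820 s⁻¹)
    intermediate C → side product B (k = 0.00390 s⁻¹)
    coupling partner + protic impurity → quenched reagent (k = 0.440 M⁻¹ s⁻¹)
    2 coupling partner → homo dimer (k = 0.220 M⁻¹ s⁻¹)

- The same subtraction at 1.50 min gives 11.2 mM, held as quenched reagent 2.53 mM and homo dimer 4.34 mM, two coupling partner each. At the start of this flask, homo dimer formation removed coupling partner at 0.0114 s⁻¹, faster than the protic impurity at 0.00264 s⁻¹.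
- In the neighbour with 80 mM of substrate, the north-run draw of 9.68 mM, carried over unchanged as a rough figure, leaves coupling partner for 20.4% of the substrate. The computed neighbour holds more than that, 22.5% as intermediate B and side product A, for its own draw at 3.00 min is smaller, 6.60 mM, and intermediate C leads at 27.9%.

Readings and results are simulated on assumed constants; noise was put on by code.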